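Assumption: the given SMILES is the (3R,4R) enantiomer (at each centre CH2O > ring CH > CH2Ar > H); oxolane = tetrahydrofuran ring.

**Retrosynthetic overview**

1. Aryl–alkyne bonds (twice): dipropargyl ether 1 and 4-iodo-1,2-dimethoxybenzene 2 are the precursors, through mono-coupled alkyne 3, of the symmetric 1,6-diyne 4.
2. Key disconnection, oxolane C3–C4 bond: 4 is closed by alkyne–alkyne oxidative coupling on rhodium, which forms the oxolane ring and a rhodacyclopentadiene ring in the same event (bicycle 5); H2 then opens the metallacycle to the C2-symmetric (3Z,4Z)-diene 6.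
3. Both stereocentres: 6 is the precursor, through mono-ene 7, of the (3R,4R) target 8 by catalyst-controlled double hydrogenation.
4. Ring order: the arene rings are bought; oxolane and metallacycle close together in step 2; no ring is formed afterwards.

**Route**

Step 1
Reactants: 1 dipropargyl ether (3-(prop-2-yn-1-yloxy)prop-1-yne); 2 4-iodo-1,2-dimethoxybenzene (2.1 equiv)
Product: 4 bis[3-(3,4-dimethoxyphenyl)prop-2-yn-1-yl] ether, via mono-coupled alkyne 3 (not isolated)
Conditions: Pd(PPh3)2Cl2 (2 mol %), CuI (4 mol %), Et3N/THF (1:1), degassed, 25 °C, 12 h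
Reagents that add atoms: none
Why: Twofold Sonogashira coupling (oxidative addition of the aryl iodide to zerovalent palladium formed in situ, transmetalation from the copper acetylide, reductive elimination), once on each terminal alkyne; no stereocentre is formed.

Step 2
Reactants: 4 bis[3-(3,4-dimethoxyphenyl)prop-2-yn-1-yl] ether
Product: 6 (3Z,4Z)-3,4-bis(3,4-dimethoxybenzylidene)oxolane, via oxolane-fused rhodacyclopentadiene 5 (not isolated)
Conditions: Rh(cod)2OTf (5 mol %), 2,2'-bis(diphenylphosphino)biphenyl (BIPHEP, 5 mol %), H2 (1 atm), ClCH2CH2Cl (0.1 M), 25 °C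
Reagents that add atoms: none
Why: Hydrogen-mediated reductive cyclization of a 1,6-diyne on a cationic rhodium–bisphosphine catalyst (known reaction type): oxidative coupling of the two alkynes at monovalent rhodium makes the C3–C4 bond and so closes the oxolane and the rhodacyclopentadiene ring together (trivalent rhodium bicycle 5); H2 then cleaves both Rh–C bonds with retention, so each aryl group ends cis to the ring CH2O (Z,Z), only H2 is added and no stereocentre is formed.

Step 3
Reactants: 6 (3Z,4Z)-3,4-bis(3,4-dimethoxybenzylidene)oxolane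
Product: 8 (3R,4R)-3,4-bis(3,4-dimethoxybenzyl)oxolane, via (3R,4Z)-mono-ene 7 (not isolated)
Conditions: [Ir(cod)((S)-tBu-PHOX)][B(3,5-(CF3)2C6H3)4] (2 mol %), H2 (50 bar), CH2Cl2, 25 °C, 12 h
Reagents that add atoms: none
Why: Proposed new method: double asymmetric hydrogenation of a cyclic 2,3-disubstituted 1,4-diaryl-1,3-diene is not described, but each C=C is an unfunctionalised trisubstituted aryl alkene of the kind that cationic Ir–phosphinooxazoline catalysts reduce by 1,2-syn addition of H2 with high face selectivity (closest known reactions: Ir–N,P hydrogenation of (E)-1,2-diphenylpropene and the two-stage Ir hydrogenation of 2,3-diarylbutadienes to C2-symmetric alkanes); the two alkenes of C2-symmetric 6 present homotopic faces, so the same catalyst preference sets R at C3 and then R at C4 (via 7), which places the benzyl groups trans, and the reaction is a pure addition of H2.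

**Compound list**

1 | dipropargyl ether (3-(prop-2-yn-1-yloxy)prop-1-yne) | C#CCOCC#C | starting material
2 | 4-iodo-1,2-dimethoxybenzene | COc1ccc(I)cc1OC | starting material
3 | 1,2-dimethoxy-4-[3-(prop-2-yn-1-yloxy)prop-1-yn-1-yl]benzene (mono-coupled alkyne) | COc1ccc(C#CCOCC#C)cc1OC | intermediate
4 | bis[3-(3,4-dimethoxyphenyl)prop-2-yn-1-yl] ether | COc1ccc(C#CCOCC#Cc2ccc(OC)c(OC)c2)cc1OC | intermediate
5 | cationic trivalent-rhodium metallacycle: 6,8-bis(3,4-dimethoxyphenyl)-3-oxa-7-rhodabicyclo[3.3.0]octa-1(8),5-diene with BIPHEP on Rh, triflate salt | COc1ccc(cc1OC)C1=C2COCC2=C(c2ccc(OC)c(OC)c2)[Rh-]13[P+](c2ccccc2)(c2ccccc2)c2ccccc2-c2ccccc2[P+]3(c2ccccc2)c2ccccc2.[O-]S(=O)(=O)C(F)(F)F | intermediate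
6 | (3Z,4Z)-3,4-bis(3,4-dimethoxybenzylidene)oxolane | COc1ccc(cc1OC)/C=C1\COC/C1=C\c1ccc(OC)c(OC)c1 | intermediate
7 | (3R,4Z)-3-(3,4-dimethoxybenzyl)-4-(3,4-dimethoxybenzylidene)oxolane | COc1ccc(C[C@H]2COC/C2=C\c2ccc(OC)c(OC)c2)cc1OC | intermediate
8 | (3R,4R)-3,4-bis(3,4-dimethoxybenzyl)oxolane (trans-3,4-bis(3,4-dimethoxybenzyl)tetrahydrofuran) | COc1ccc(C[C@H]2COC[C@@H]2Cc2ccc(OC)c(OC)c2)cc1OC | target

**Totals**

Total steps: 3. Longest linear sequence: 3.

**Steps most likely to fail, with fallbacks**

Step 3 (highest risk). Three things can go wrong.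
- After the first hydrogenation, the catalyst must deliver H2 to the face of 7 that carries the new benzyl group. Substrate bias favours the other face, which gives the cis (meso) isomer.
- Acidic iridium hydrides may isomerise 6 or 7 towards 3,4-dibenzylfuran.
- The sense of induction rests on an analogy: the (S)-ligand gives (R)-1,2-diphenylpropane from (E)-1,2-diphenylpropene, as best I recall. Here ring C4 maps onto the phenyl-bearing position and ring CH2O onto methyl. If the (3S,4S) product forms, the (R)-ligand is used.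

The meso isomer is a diastereomer and can be removed by chromatography or crystallisation; the ee of the trans product is upgraded because the minor enantiomer of 7 is drained into the meso compound.

Fallback, setting out from 2 and coming back at 8: the stereocentres are set by auxiliary-controlled oxidative enolate dimerization instead.
- Heck reaction of 2 with acrylic acid (Pd(OAc)2, Et3N, MeCN, 80 °C) gives (E)-3-(3,4-dimethoxyphenyl)acrylic acid F4.
- H2 with 10% Pd/C in EtOAc gives 3-(3,4-dimethoxyphenyl)propanoic acid F5.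
- Pivaloyl chloride/Et3N, then (S)-4-isopropyloxazolidin-2-one with LiCl, gives (S)-3-[3-(3,4-dimethoxyphenyl)propanoyl]-4-isopropyloxazolidin-2-one F6.
- LiN(iPr)2 in THF at −78 °C, then TiCl4, couples two enolates anti to the isopropyl groups to give (2R,3R)-2,3-bis(3,4-dimethoxybenzyl)-1,4-bis[(S)-4-isopropyl-2-oxooxazolidin-3-yl]butane-1,4-dione F7.
- LiBH4 in THF/MeOH gives (2R,3R)-2,3-bis(3,4-dimethoxybenzyl)butane-1,4-diol F8.
- Catalytic TsOH in refluxing toluene closes the oxolane with loss of water to give 8, without touching the stereocentres.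

Step 2. The diyne may undergo plain alkyne hydrogenation or [2+2+2] oligomerisation on rhodium, or the diene may aromatise to the furan on work-up.

Fallback, setting out from 4 and coming back at 6: stoichiometric reductive coupling on titanium with a separate protonolysis, without H2.
- Ti(OiPr)4 (1.2 equiv) and i-PrMgCl (2.4 equiv) in Et2O at −78 to −50 °C give a low-valent titanium–propene complex.
- This couples the two alkynes to 6,8-bis(3,4-dimethoxyphenyl)-7,7-di(propan-2-yloxy)-3-oxa-7-titanabicyclo[3.3.0]octa-1(8),5-diene F3; again the oxolane and the metallacycle close together.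
- Cold aqueous HCl replaces both Ti–C bonds by C–H with retention and returns 6.

Step 1. Oxidative alkyne homocoupling of the terminal diyne, incomplete second coupling (3 left over) or base-induced propargyl–allenyl isomerisation can lower the yield.

Fallback, setting out from 2 and coming back at 4: build the ether bond last.
- Sonogashira coupling of 2 with prop-2-yn-1-ol (Pd(PPh3)2Cl2, CuI, Et3N) gives 3-(3,4-dimethoxyphenyl)prop-2-yn-1-ol F1.
- Half of it is converted with MsCl/Et3N (CH2Cl2, −20 °C) into 3-(3,4-dimethoxyphenyl)prop-2-yn-1-yl methanesulfonate F2.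
- The other half is deprotonated with NaH (THF, 0 °C) and alkylated with F2 (Williamson ether synthesis) to give 4.

**Further compounds**

F1 | step 1 | 3-(3,4-dimethoxyphenyl)prop-2-yn-1-ol | COc1ccc(C#CCO)cc1OC
F2 | step 1 | 3-(3,4-dimethoxyphenyl)prop-2-yn-1-yl methanesulfonate | COc1ccc(C#CCOS(C)(=O)=O)cc1OC
F3 | step 2 | 6,8-bis(3,4-dimethoxyphenyl)-7,7-di(propan-2-yloxy)-3-oxa-7-titanabicyclo[3.3.0]octa-1(8),5-diene | COc1ccc(cc1OC)C1=C2COCC2=C(c2ccc(OC)c(OC)c2)[Ti]1(OC(C)C)OC(C)C
F4 | step 3 | (E)-3-(3,4-dimethoxyphenyl)acrylic acid | COc1ccc(/C=C/C(=O)O)cc1OC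
F5 | step 3 | 3-(3,4-dimethoxyphenyl)propanoic acid | COc1ccc(CCC(=O)O)cc1OC
F6 | step 3 | (S)-3-[3-(3,4-dimethoxyphenyl)propanoyl]-4-isopropyloxazolidin-2-one | COc1ccc(CCC(=O)N2[C@@H](C(C)C)COC2=O)cc1OC
F7 | step 3 | (2R,3R)-2,3-bis(3,4-dimethoxybenzyl)-1,4-bis[(S)-4-isopropyl-2-oxooxazolidin-3-yl]butane-1,4-dione | O=C(N1[C@@H](C(C)C)COC1=O)[C@H](Cc1ccc(OC)c(OC)c1)[C@@H](Cc1ccc(OC)c(OC)c1)C(=O)N1[C@@H](C(C)C)COC1=O
F8 | step 3 | (2R,3R)-2,3-bis(3,4-dimethoxybenzyl)butane-1,4-diol | OC[C@H](Cc1ccc(OC)c(OC)c1)[C@@H](Cc1ccc(OC)c(OC)c1)CO
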